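**Retrosynthetic overview**

1. 22 ⇐ 4-ketone 21 (isopropyl addition) ⇐ 6α-veratrate 4α-silyl ether 19 ⇐ β,γ-enone 16 ⇐ trans-fused 6,9-dione 13; all of this is functional-group work on one hydroazulene dione.
2. 13 ⇐ retro-aldol scission of C6–C10 in the tetracyclic β-silyloxy cyclobutyl ketone 9 ⇐ photoadduct 7 (the C8 methyl is added on 7, where only C8 can enolise).
3. 7 ⇐ intramolecular [2+2] (bonds C5–C6 and C1–C10) of the diisopropylsilylene-tethered enone–alkene 6 ⇐ (R)-3-methylcyclopent-2-enol 2 + i-Pr2SiCl2 + cyclopentane-1,3-dione.
4. Feature: the seven-membered ring C1–C10–C9–C8–C7–C6–C5 is a five-carbon 1,3-dione unit (C6 to C10; oxygen at C6, the carbonyl that becomes the C8=C9 alkene at C9) set across the C1–C5 bond of a methylcyclopentane, so C6(O)–C5–C1–C10–C9 is a 1,5-dicarbonyl (de Mayo) retron.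
5. Ring order: cyclopentane (from 1) → cyclobutane plus temporary dioxasilinane (step 3) → cycloheptane by two-carbon ring expansion (step 5).

Key step: step 3

Remark: daucane locants are used throughout (C1 methyl-bearing fusion carbon, C4 carbinol carbon, C5 fusion CH, C6 ester carbon, C8 methyl-bearing carbon); β is the face of the C1 methyl, α the opposite face. The dione partner is kept symmetrical so that its O-silylation has a single outcome, and sp3 C8 is carried as an epimer mixture.

**Route**

Step 1
Reactants: 1 3-methylcyclopent-2-en-1-one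
Product: 2 (R)-3-methylcyclopent-2-en-1-ol
Conditions: (S)-2-methyl-CBS-oxazaborolidine (0.1 equiv), catecholborane, toluene, −78 °C; aq. NaOH work-up; used without acid contact
Reagents that add atoms: none
Why: Corey–Bakshi–Shibata (CBS) reduction: the oxazaborolidine binds the carbonyl with the larger alkenyl arm away from the catalyst and delivers hydride 1,2 to one face, which for the (S)-catalyst should give the (R)-allylic alcohol that later fixes every other stereocentre.

Step 2
Reactants: 2 (R)-3-methylcyclopent-2-en-1-ol; 3 dichlorodiisopropylsilane; 4 cyclopentane-1,3-dione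
Product: 6 3-{[diisopropyl((R)-3-methylcyclopent-2-en-1-yloxy)silyl]oxy}cyclopent-2-en-1-one, via chlorosilyl ether 5 (not isolated)
Conditions: 3 (1.05 equiv), Et3N, 4-(dimethylamino)pyridine (cat.), CH2Cl2, −78 → 0 °C; then 4, Et3N, MeCN, 0 °C → rt; anhydrous filtration through Et3N-washed silica
Reagents that add atoms: none
Why: Stepwise substitution at silicon: the hindered i-Pr2Si centre gives up its second chloride much more slowly than the first so monochloride 5 forms cleanly, and the triethylammonium enolate of the symmetrical dione 4 then silylates on oxygen with only one possible enol ether; the C4 stereocentre is untouched.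

Step 3
Reactants: 6 silylene-tethered enone–alkene
Product: 7 tetracyclic photoadduct (cis-anti-cis cyclobutane; silylene bridge from 4α-O to 6-O; 9-ketone; 5β-H)
Conditions: hν (medium-pressure Hg lamp, uranium-glass filter, λ > 330 nm), degassed dry MeCN, 0.005 M, 0 °C
Reagents that add atoms: none
Why: Excitation of the 3-silyloxy enone and intersystem crossing give its triplet, whose β-carbon C6 bonds to C5 of the tethered cyclopentene; the resulting C10/C1 1,4-diradical spin-inverts and closes the cyclobutane, i.e. an intramolecular enone–alkene [2+2] photocycloaddition of the de Mayo type with a temporary silicon tether. The first bond closes the six-membered 1,3-dioxa-2-silacyclohexane ring in 6-exo mode (the alternative C6–C1 bond would need a seven-membered ring), and the second bond closes the four-membered ring by radical–radical coupling. C5 is set because the six-membered ring can only be cis-fused to the cyclopentene, so C6 arrives on the face of the C4 oxygen (α); C1 is set because a cyclobutane on a five-membered ring must be cis, so C10 is also α and the methyl stays β. C6 and C10 follow from the necessarily cis 4/5 fusion of the cyclopentanone and from the silylene bridge, which holds O6 on the cyclopentane side and so forces the cis-anti-cis arrangement. The step needs head-to-head regiochemistry (C6 to C5, C10 to C1) and α-face addition; both are secured by the short O–Si–O tether from the (R)-configured C4 oxygen, while the Thorpe–Ingold effect of the two isopropyl groups favours the folded reactive conformer. Irradiation above 330 nm excites only the enone chromophore, so the saturated ketone product should not undergo α-cleavage.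

Step 4
Reactants: 7 tetracyclic photoadduct
Product: 9 8-methyl photoadduct (C8 epimers; otherwise as 7), via lithium enolate 8 (not isolated)
Conditions: LiN(i-Pr)2 (1.1 equiv), THF, −78 °C; MeI, −78 → −40 °C
Reagents that add atoms: iodomethane (MeI), CI
Why: Kinetic enolate alkylation: the only α-position that enolises readily is C8, because C10–H sits on the cyclobutane ring fusion where an enolate double bond would be badly strained, so the methyl group enters at C8 (its configuration is irrelevant, C8 becomes sp2 later).

Step 5
Reactants: 9 8-methyl photoadduct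
Product: 11 cis-fused 4α-hydroxy-1β,8-dimethylbicyclo[5.3.0]decane-6,9-dione (5β-H; C8 epimers), via cyclobutanediol 10 (not isolated)
Conditions: Bu4NF (2.5 equiv), THF, 0 °C; aq. NH4Cl
Reagents that add atoms: none
Why: Fluoride cleaves both Si–O bonds and the freed tertiary cyclobutanol, a strained β-hydroxy ketone, undergoes retro-aldol scission of C6–C10 (the ring-expansion half of the de Mayo sequence) to give the cycloheptane-1,4-dione with C1, C4 and C5 unchanged.

Step 6
Reactants: 11 cis-fused hydroxy dione
Product: 12 cis-fused 4α-(tert-butyldimethylsilyloxy)-1β,8-dimethylbicyclo[5.3.0]decane-6,9-dione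
Conditions: TBSCl, imidazole, DMF, rt
Reagents that add atoms: tert-butyldimethylsilyl chloride (TBSCl), CC(C)(C)[Si](C)(C)Cl
Why: Standard silylation of the secondary alcohol, which removes the free hydroxyl that could add to C9 as an internal hemiketal or be lost by β-elimination, and places a bulky group next to C6.

Step 7
Reactants: 12 cis-fused silyl ether dione
Product: 13 trans-fused 4α-(tert-butyldimethylsilyloxy)-1β,8-dimethylbicyclo[5.3.0]decane-6,9-dione (5α-H)
Conditions: 1,8-diazabicyclo[5.4.0]undec-7-ene (DBU, 0.3 equiv), toluene, rt → 40 °C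
Reagents that add atoms: none
Why: Amidine-base epimerisation through the C5–C6 enol(ate) under thermodynamic control: the trans-fused isomer should be favoured because it takes the C6 carbonyl arm off the face of the vicinal 4α-silyloxy group and out of the concave cis-hydroazulene, and the poor silyloxide leaving group should resist E1cB loss under these mild conditions.

Step 8
Reactants: 13 trans-fused dione
Product: 14 trans-fused 4α-(tert-butyldimethylsilyloxy)-9-hydroxy-1β,8-dimethylbicyclo[5.3.0]decan-6-one (9-OH cis to 8-CH3)
Conditions: LiBH(s-Bu)3 (1.05 equiv), THF, −78 °C; NaOH, H2O2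
Reagents that add atoms: none
Why: Sterically governed hydride transfer from a bulky trialkylborohydride: the C9 carbonyl (flanked by CH(CH3) and CH2) should react well before the C6 carbonyl, whose α-carbon C5 carries both the quaternary C1 and the silyloxy-bearing C4, and hydride enters anti to the C8 methyl so that 9-OH is cis to 8-CH3.

Step 9
Reactants: 14 9-hydroxy-6-ketone
Product: 16 trans-fused 4α-(tert-butyldimethylsilyloxy)-1β,8-dimethylbicyclo[5.3.0]dec-8-en-6-one, via dichlorophosphate 15 (not isolated)
Conditions: POCl3, pyridine, 0 → 50 °C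
Reagents that add atoms: none
Why: Dehydration by E2 anti-elimination from the dichlorophosphate: in the cis 9-ol the tertiary C8–H is antiperiplanar to the leaving group and Zaitsev elimination should give the trisubstituted C8=C9 alkene, the weakly basic medium leaving the β,γ-unsaturated ketone unconjugated.

Step 10
Reactants: 16 β,γ-unsaturated ketone
Product: 17 trans-fused 4α-(tert-butyldimethylsilyloxy)-1β,8-dimethylbicyclo[5.3.0]dec-8-en-6α-ol
Conditions: Li, NH3(l), THF, t-BuOH, −78 °C; NH4Cl
Reagents that add atoms: none
Why: Dissolving-metal reduction of the ketone gives the thermodynamically preferred alcohol, here the equatorial 6α-ol (H6 anti to H5) that avoids the 1,3-diaxial clash with the C1 methyl suffered by the 6β-epimer; the isolated trisubstituted alkene and the silyl ether are inert.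

Step 11
Reactants: 17 6α-alcohol; 18 3,4-dimethoxybenzoyl chloride
Product: 19 6α-(3,4-dimethoxybenzoyloxy) 4α-silyl ether
Conditions: 18, Et3N, 4-(dimethylamino)pyridine, CH2Cl2, rt
Reagents that add atoms: none
Why: DMAP-catalysed acylation of the secondary alcohol by the acid chloride (nucleophilic catalysis via the acylpyridinium), with retention at C6.

Step 12
Reactants: 19 ester silyl ether
Product: 20 6α-(3,4-dimethoxybenzoyloxy)-1β,8-dimethylbicyclo[5.3.0]dec-8-en-4α-ol (trans-fused)
Conditions: HF·pyridine, THF/pyridine, 0 °C → rt
Reagents that add atoms: none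
Why: Fluoride-driven cleavage of the secondary silyl ether under non-basic conditions, so the aryl ester neither hydrolyses nor migrates to the freed 4-hydroxyl.

Step 13
Reactants: 20 4α-alcohol
Product: 21 6α-(3,4-dimethoxybenzoyloxy)-1β,8-dimethylbicyclo[5.3.0]dec-8-en-4-one (trans-fused)
Conditions: Dess–Martin periodinane, NaHCO3, CH2Cl2, 0 °C → rt; used promptly
Reagents that add atoms: none
Why: Dess–Martin oxidation of the secondary alcohol under buffered, essentially neutral conditions, which should spare the β-acyloxy ketone from elimination and leave C5 in its trans-fused configuration.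

Step 14
Reactants: 21 4-ketone
Product: 22 target, 4β-hydroxy-4α-isopropyl-1β,8-dimethyl-trans-bicyclo[5.3.0]dec-8-en-6α-yl 3,4-dimethoxybenzoate
Conditions: i-PrMgCl, anhydrous CeCl3 (pre-stirred), THF, −78 °C; aq. NH4Cl
Reagents that add atoms: isopropylmagnesium chloride, CC(C)[Mg]Cl
Why: Organocerium 1,2-addition (Imamoto conditions): the weakly basic, strongly oxophilic reagent adds to the cyclopentanone faster than it enolises it or attacks the hindered electron-rich aryl ester, and it approaches the α-face (syn to 5-H) because the C1 angular methyl screens the β-face across the five-membered ring, giving the 4β-hydroxy-4α-isopropyl centre.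

**Compound list**

1 | 3-methylcyclopent-2-en-1-one | CC1=CC(=O)CC1 | starting material
2 | (R)-3-methylcyclopent-2-en-1-ol | CC1=C[C@H](O)CC1 | intermediate
3 | dichlorodiisopropylsilane | CC(C)[Si](Cl)(Cl)C(C)C | starting material
4 | cyclopentane-1,3-dione | O=C1CCC(=O)C1 | starting material
5 | chloro(diisopropyl)[(R)-3-methylcyclopent-2-en-1-yloxy]silane (not isolated) | CC1=C[C@H](O[Si](Cl)(C(C)C)C(C)C)CC1 | intermediate
6 | 3-{[diisopropyl((R)-3-methylcyclopent-2-en-1-yloxy)silyl]oxy}cyclopent-2-en-1-one | CC1=C[C@H](O[Si](C(C)C)(C(C)C)OC2=CC(=O)CC2)CC1 | intermediate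
7 | tetracyclic photoadduct, cis-anti-cis cyclobutane, silylene bridge 4α-O to 6-O, 9-ketone, 5β-H | O=C1CC[C@]2(O[Si](C(C)C)(C(C)C)O3)[C@H]1[C@@]4(C)CC[C@@H]3[C@@H]24 | intermediate
8 | lithium C8=C9 enolate of 7 (not isolated) | [Li]OC1=CC[C@]2(O[Si](C(C)C)(C(C)C)O3)[C@H]1[C@@]4(C)CC[C@@H]3[C@@H]24 | intermediate
9 | 8-methyl photoadduct (C8 epimers) | O=C1C(C)C[C@]2(O[Si](C(C)C)(C(C)C)O3)[C@H]1[C@@]4(C)CC[C@@H]3[C@@H]24 | intermediate
10 | desilylated cyclobutanediol, 4α,6-dihydroxy-9-ketone (not isolated) | O=C1C(C)C[C@]2(O)[C@H]1[C@@]3(C)CC[C@@H](O)[C@@H]23 | intermediate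
11 | cis-fused 4α-hydroxy-1β,8-dimethylbicyclo[5.3.0]decane-6,9-dione (5β-H) | O=C1CC(C)C(=O)C[C@@]2(C)CC[C@@H](O)[C@@H]12 | intermediate
12 | cis-fused 4α-(tert-butyldimethylsilyloxy)-1β,8-dimethylbicyclo[5.3.0]decane-6,9-dione | O=C1CC(C)C(=O)C[C@@]2(C)CC[C@@H](O[Si](C)(C)C(C)(C)C)[C@@H]12 | intermediate
13 | trans-fused 4α-(tert-butyldimethylsilyloxy)-1β,8-dimethylbicyclo[5.3.0]decane-6,9-dione (5α-H) | O=C1CC(C)C(=O)C[C@@]2(C)CC[C@@H](O[Si](C)(C)C(C)(C)C)[C@H]12 | intermediate
14 | trans-fused 4α-(tert-butyldimethylsilyloxy)-9-hydroxy-1β,8-dimethylbicyclo[5.3.0]decan-6-one (9-OH cis to 8-CH3, C8 epimers) | O=C1CC(C)C(O)C[C@@]2(C)CC[C@@H](O[Si](C)(C)C(C)(C)C)[C@H]12 | intermediate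
15 | 9-dichlorophosphate of 14 (not isolated) | O=C1CC(C)C(OP(=O)(Cl)Cl)C[C@@]2(C)CC[C@@H](O[Si](C)(C)C(C)(C)C)[C@H]12 | intermediate
16 | trans-fused 4α-(tert-butyldimethylsilyloxy)-1β,8-dimethylbicyclo[5.3.0]dec-8-en-6-one | O=C1CC(C)=CC[C@@]2(C)CC[C@@H](O[Si](C)(C)C(C)(C)C)[C@H]12 | intermediate
17 | trans-fused 4α-(tert-butyldimethylsilyloxy)-1β,8-dimethylbicyclo[5.3.0]dec-8-en-6α-ol | O[C@H]1CC(C)=CC[C@@]2(C)CC[C@@H](O[Si](C)(C)C(C)(C)C)[C@H]12 | intermediate
18 | 3,4-dimethoxybenzoyl chloride | COc1ccc(C(=O)Cl)cc1OC | starting material
19 | 6α-(3,4-dimethoxybenzoyloxy) 4α-silyl ether | COc1ccc(C(=O)O[C@H]2CC(C)=CC[C@@]3(C)CC[C@@H](O[Si](C)(C)C(C)(C)C)[C@H]23)cc1OC | intermediate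
20 | 6α-(3,4-dimethoxybenzoyloxy) 4α-alcohol | COc1ccc(C(=O)O[C@H]2CC(C)=CC[C@@]3(C)CC[C@@H](O)[C@H]23)cc1OC | intermediate
21 | 6α-(3,4-dimethoxybenzoyloxy) 4-ketone | COc1ccc(C(=O)O[C@H]2CC(C)=CC[C@@]3(C)CCC(=O)[C@H]23)cc1OC | intermediate
22 | CNP0153023.1, 4β-hydroxy-4α-isopropyl-1β,8-dimethyl-trans-bicyclo[5.3.0]dec-8-en-6α-yl 3,4-dimethoxybenzoate | COc1ccc(C(=O)O[C@H]2CC(C)=CC[C@@]3(C)CC[C@@](O)(C(C)C)[C@H]23)cc1OC | target

**Step count**

Total steps: 14. Longest linear sequence: 14 steps (1 → 22).

**Steps most likely to fail**

Step 3 (photocycloaddition). The vinylogous silyl ester linkage may be lost by adventitious hydrolysis or photodesilylation before the ring closes, and over-irradiation may cleave the product ketone, so that little tetracycle accumulates. The fallback replaces the silicon tether by a carbon acetal tether and sets out from 2. Vinyl transfer ([Ir(cod)Cl]2, Na2CO3, vinyl acetate, toluene, 100 °C) should give the vinyl ether F1. Addition of the acidic enol of 4 across it (pyridinium p-toluenesulfonate cat., CH2Cl2, 0 °C) should give the 1-alkoxyethyl enol ether F2. Irradiation as in step 3 should give the 1,3-dioxane-bridged photoadduct F3, and LiN(i-Pr)2 then MeI its 8-methyl derivative F4. Mild hydrolysis (AcOH, H2O, THF; then K2CO3, MeOH) frees cyclobutanediol 10, which ring-expands, and the route is rejoined at 11.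

Step 8 (selective reduction at C9). Hydride delivery may fail to distinguish the two ring carbonyls, giving reduction at C6 or at both. The fallback moves the reduction ahead of the ring-fusion epimerisation and sets out from 12, where the C6 carbonyl lies on the concave face of the cis-fused bicycle directly beside the cis silyloxy group. LiBH(s-Bu)3 at −78 °C should then give the cis-fused 9-hydroxy-6-ketone F5, and DBU epimerisation of C5 returns the route at 14.

Step 14 (isopropyl addition). The hindered ketone may be deprotonated at C5 with expulsion of the C6 carboxylate, may be reduced by hydride transfer from the secondary alkyl nucleophile, or may react so slowly that the ester is attacked. The fallback uses a smaller sp2 nucleophile without transferable β-hydride and sets out from 21. 2-Propenylmagnesium bromide with CeCl3 (THF, −78 °C) should give the isopropenyl carbinol F6 by the same α-face approach. Hydrogenation with RhCl(PPh3)3 and H2 in benzene, which saturates the 1,1-disubstituted alkene in preference to the trisubstituted ring alkene, returns the route at 22.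

**Further compounds**

F1 | step 3 | (R)-3-methylcyclopent-2-en-1-yl vinyl ether | CC1=C[C@H](OC=C)CC1
F2 | step 3 | 3-{1-[(R)-3-methylcyclopent-2-en-1-yloxy]ethoxy}cyclopent-2-en-1-one (acetal epimers) | CC1=C[C@H](OC(C)OC2=CC(=O)CC2)CC1
F3 | step 3 | acetal-bridged tetracyclic photoadduct (ethylidene in place of the silylene of 7) | O=C1CC[C@]2(OC(C)O3)[C@H]1[C@@]4(C)CC[C@@H]3[C@@H]24
F4 | step 3 | 8-methyl acetal-bridged photoadduct | O=C1C(C)C[C@]2(OC(C)O3)[C@H]1[C@@]4(C)CC[C@@H]3[C@@H]24
F5 | step 8 | cis-fused 4α-(tert-butyldimethylsilyloxy)-9-hydroxy-1β,8-dimethylbicyclo[5.3.0]decan-6-one | O=C1CC(C)C(O)C[C@@]2(C)CC[C@@H](O[Si](C)(C)C(C)(C)C)[C@@H]12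
F6 | step 14 | 4β-hydroxy-4α-isopropenyl-1β,8-dimethyl-trans-bicyclo[5.3.0]dec-8-en-6α-yl 3,4-dimethoxybenzoate | COc1ccc(C(=O)O[C@H]2CC(C)=CC[C@@]3(C)CC[C@@](O)(C(C)=C)[C@H]23)cc1OC
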